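All runs are calculated for an exercise; scatter was added.

A one-step world, in which L passes straight to D, is the plainest picture of this flask of L under held gas J, and the earlier runs, elm and alder, put it to the test.

common to all: J 46 mM (held)
- elm: L 0.074 M; run made earlier
- alder: L 0.17 M; run made earlier
- flask: L 0.11 M; time 25 min

| run | time / min | D / % | L / % |
|---|---|---|---|
| elm | 2.00 | 0.3 | 95.8 |
| elm | 5.00 | 0.8 | 89.2 |
| elm | 10.0 | 2.7 | 80.2 |
| elm | 25.0 | 15.7 | 58.1 |
| alder | 2.00 | 0 | 95.7 |
| alder | 5.00 | 0 | 90.1 |
| alder | 10.0 | 2.9 | 80.4 |
| alder | 25.0 | 14.2 | 58.1 |

(each reading ± 0.3 percentage points)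

- at the start none of Q is dissolved
- the analysis behind the earlier runs scatters by 0.3 percentage points, standard deviation
- what may be going on: L -> G; Q + G -> D; J <-> Q

- D at 25 min, in percent of the L charged
- the change that raises the amount of D at 25 min, in percent of the L charged most ("none" if none brings more than 2 percentage points) (Saturday's / Friday's / none)
- amount of D at 25 min, in percent of the L charged, after Friday's

- Saturday's: doubling the saturation concentration of J, all else as stated
- Friday's: doubling the transfer coefficient of J, all else as stated

L stands at 58.1 % in elm and 58.1 % in alder at 25.0 min, so its loss is first order, with k = 0.0217 min⁻¹ and a half-life of 31.9 min. The one-step world would put 41.9 % D in the flask at 25 min, yet elm read 15.7 %.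

The missing part stands as G, so a second step joins: τ_G, the lifetime of G, is the mean G between 10.0 min and 25.0 min divided by the D made per minute there, which treats G as pseudo-first-order while Q stays level. Elm reads 25.0 min and alder 29.5 min, so the flask's charge interpolates to 26.7 min. Two steps in series then give 15.8 % D.

The last process is Q dissolving from zero: the same series on elm gives 16.6 %, more than its reading by 0.89 percentage points, and taking that lag off leaves my own 14.9 %. Saturday's, doubling the Q that G meets, brings τ_G to 13.3 min and D to 23.6 %, a gain of 8.7 points. Friday's works on that lag, which this rough reckoning reads on elm as 0.89 points, less than Saturday's reckoned gain.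

The forecast gives 15.1 %, picks Saturday's and puts Friday's at 16.1 %, on these grounds: “Transfer is therefore only mildly limiting.”

The simulation gives 15.2 %, with Saturday's gaining 8.9 points and Friday's 1.4 points, to 16.6 %.

    L → G (k = 0.0217 min⁻¹)
    Q + G → D (k = 0.950 M⁻¹ min⁻¹)
    J ⇌ Q, rate k3*(csat - [Q]) (kL = 0.163 min⁻¹)

The flask's D moves by 5 points when it is read at 19.8 min or 29.9 min, whereas the charge of L has to reach 0.793 M for the same move, so the clock is the thing to watch. On the neighbouring flask, the same charge left until 1.0 h, the carried 26.7 min with the same lag gives 49.0 % D. That flask holds L 27.2 %, G 23.1 % and D 49.7 %.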